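**Plan**

- Retrosynthesis: after adjusting C-7 (methyl ester) and C-3 (ketone), ring A is cut at C-1–C-10. This leaves a γ-lactone (O–C-19–C-4–C-5–C-10) cis-fused to ring B, with H still on C-10 and a 2-bromoacryloyl arm (C-3, C-2, C-1) on C-4. Further cuts: C-3–C-4 (aldol), C-4–C-5 (Michael), C-6–C-7 (carbonylation), C-13–C-16 (radical), C-8–C-14 and C-9–C-11 (Diels–Alder).
- Forward order of rings: B (cyclopentenone) → C (Diels–Alder with butadiene) → D (5-exo vinyl-radical closure, then hydration at C-16) → lactone ring (malonate Michael addition tethered to the 10α oxygen) → A (key closure).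
- Enabling feature: C-10 is the carbinol carbon of the γ-lactone and a ring-fusion CH. In the lactone/ring B bicycle H-10 and the acyl arm on C-4 are cis-1,3, so C-2 lies five atoms from H-10 and C-1 six atoms from C-10. A vinyl radical at C-2 can therefore take H-10, and the C-10 radical closes ring A on C-1.
- Stereochemistry: C-8/C-9 from the catalyst-controlled Diels–Alder. The rest is relayed: C-16 (exo hydration), C-10–O (convex-face hydride), C-5 (tether, cis-fused lactone), C-6 (equilibration), C-4 (exo-face aldol), quaternary C-10 (retention enforced by the lactone), C-3 (bulky hydride).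

Key step: step 17

Remark: gibberellane numbering (C-1 to C-19) is used for all intermediates. The catalyst enantiomer in step 4 is the one that exposes the enone face leading to the 8,9-configuration of the target; it is chosen by trial.

**Route**

Step 1
Reactants: 1 cyclopentane-1,3-dione; 2 2,3-dibromoprop-1-ene
Product: 3 2-(2-bromoprop-2-en-1-yl)cyclopentane-1,3-dione
Conditions: KOH (1 equiv), H2O, 60 °C
Reagents that add atoms: none
Why: C-alkylation of the 1,3-dione enolate by the allylic bromide in water, where hydrogen bonding to oxygen favours the carbon terminus, is the standard entry to 2-allyl-1,3-diones and leaves the vinylic bromide untouched.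

Step 2
Reactants: 3 2-(2-bromoprop-2-en-1-yl)cyclopentane-1,3-dione
Product: 4 2-(2-bromoprop-2-en-1-yl)-3-(2-methylpropoxy)cyclopent-2-en-1-one
Conditions: 2-methylpropan-1-ol, TsOH (cat.), benzene, reflux, Dean–Stark
Reagents that add atoms: 2-methylpropan-1-ol, CC(C)CO
Why: Acid-catalysed enol etherification of the dione gives the vinylogous ester needed for a Stork–Danheiser carbonyl transposition.

Step 3
Reactants: 4 2-(2-bromoprop-2-en-1-yl)-3-(2-methylpropoxy)cyclopent-2-en-1-one
Product: 6 2-(2-bromoprop-2-en-1-yl)cyclopent-2-en-1-one, via allylic alcohol 5 (not isolated)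
Conditions: i-Bu2AlH, CH2Cl2, −78 °C; then 1 M HCl, 0 °C
Reagents that add atoms: none
Why: Stork–Danheiser sequence in which 1,2-reduction of the vinylogous ester and acid hydrolysis of the resulting enol ether, with loss of the alcohol, should give the transposed 2-substituted enone.

Step 4
Reactants: 6 2-(2-bromoprop-2-en-1-yl)cyclopent-2-en-1-one; 7 buta-1,3-diene
Product: 8 cis-7a-(2-bromoprop-2-en-1-yl)-2,3,3a,4,7,7a-hexahydro-1H-inden-1-one (rings B and C; C-8 and C-9 as in the target)
Conditions: 1-(2-methylphenyl)-3,3-diphenyltetrahydro-1H,3H-pyrrolo[1,2-c][1,3,2]oxazaborole (10 mol%, in the enantiomer that leads to 8), AlBr3 (8 mol%), CH2Cl2, −78 to −40 °C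
Reagents that add atoms: none
Why: Chiral oxazaborolidinium-catalysed Diels–Alder reaction of a cyclic enone with butadiene, in which suprafacial addition makes the ring fusion cis (H-9 syn to the bromoallyl group on C-8) and the catalyst bound to the carbonyl shields one face of the planar enone and so sets the absolute configuration of C-8 and C-9.

Step 5
Reactants: 8 cis-fused bromoallyl hydrindenone
Product: 9 tricyclic ketone (6-oxo ring B cis-fused at C-8/C-9 to the 16-methylene bicyclo[3.2.1]octane of rings C and D)
Conditions: Bu3SnH (1.3 equiv), AIBN (cat.), benzene (0.02 M), 80 °C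
Reagents that add atoms: none
Why: 5-exo-trig cyclization of the vinyl radical from the 2-bromoallyl group onto C-13 of the cyclohexene closes ring D with its exocyclic methylene, the bridge being able to form only on the face that carries C-15, and a moderate stannane concentration should trap the kinetic radical before homoallyl rearrangement.

Step 6
Reactants: 9 tricyclic ketone
Product: 10 C-6 enol triflate (C-5=C-6)
Conditions: KN(SiMe3)2, THF, −78 °C; then PhNTf2, −78 to 0 °C
Reagents that add atoms: N-phenylbis(trifluoromethanesulfonimide), O=S(=O)(N(c1ccccc1)S(=O)(=O)C(F)(F)F)C(F)(F)F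
Why: The ketone can enolize only towards C-5 because C-8 is quaternary, so O-sulfonylation of the potassium enolate should give a single enol triflate.

Step 7
Reactants: 10 C-6 enol triflate
Product: 11 methyl 5-ene-7-oate with 16-methylene (C-7 ester on C-6)
Conditions: Pd(OAc)2 (5 mol%), PPh3 (10 mol%), CO (1 atm), MeOH, Et3N, DMF, 60 °C
Reagents that add atoms: carbon monoxide, [C-]#[O+]; methanol, CO
Why: Palladium-catalysed methoxycarbonylation of an enol triflate (oxidative addition of zerovalent palladium, CO insertion, methanolysis) installs C-7 as the conjugated methyl ester.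

Step 8
Reactants: 11 methyl 5-ene-7-oate with 16-methylene
Product: 13 methyl 16-hydroxy-16-methyl 5-ene-7-oate (16-OH exo), via alkylmercury acetate 12 (not isolated)
Conditions: Hg(OAc)2, THF/H2O (1:1), rt; then NaBH4, 3 M NaOH, 0 °C
Reagents that add atoms: water, O
Why: Markovnikov oxymercuration–demercuration hydrates only the electron-rich exocyclic alkene, water attacking C-16 from the exo face syn to the one-carbon bridge C-14, so that the hydroxyl is exo and the methyl endo as in the target.

Step 9
Reactants: 13 methyl 16-hydroxy-16-methyl 5-ene-7-oate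
Product: 14 10-oxo-5-ene-7-oate (ene-1,4-dicarbonyl compound)
Conditions: Rh2(C6H10NO)4 (dirhodium tetracaprolactamate, 1 mol%), t-BuOOH (5 equiv), K2CO3 (cat.), CH2Cl2, rt
Reagents that add atoms: tert-butyl hydroperoxide, CC(C)(C)OO
Why: Radical allylic oxidation by the tert-butylperoxy radical at C-10, the only allylic methylene of the sole remaining alkene (C-8 is quaternary), should give the enone.

Step 10
Reactants: 14 10-oxo-5-ene-7-oate
Product: 15 10α-hydroxy-5-ene-7-oate
Conditions: NaBH4, CeCl3·7H2O, MeOH, −78 °C
Reagents that add atoms: none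
Why: Luche 1,2-reduction in which hydride attacks C-10 from the convex β face of the cis-fused ring B/ring C system (the α face lies under ring C), which places the hydroxyl on the α face.

Step 11
Reactants: 15 10α-hydroxy-5-ene-7-oate; 16 3-methoxy-2-methyl-3-oxopropanoic acid
Product: 17 10α-O-(3-methoxy-2-methyl-3-oxopropanoyl) ester of 15 (mixed methylmalonate)
Conditions: DCC, DMAP (cat.), CH2Cl2, 0 °C to rt
Reagents that add atoms: none
Why: Steglich esterification acylates the secondary allylic alcohol while the hindered tertiary C-16 hydroxyl should not react.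

Step 12
Reactants: 17 mixed methylmalonate
Product: 18 γ-lactone diester (lactone O–C-19–C-4–C-5–C-10 cis-fused to ring B; C-4 bears methyl and CO2Me as both epimers; H-5β; 6β-CO2Me)
Conditions: Cs2CO3 (0.3 equiv), MeCN, rt
Reagents that add atoms: none
Why: Intramolecular 5-exo-trig Michael addition of the malonate enolate to C-5 of the unsaturated ester, in which the tether from the 10α oxygen forces C-4 onto the α face of C-5 (cis-fused lactone, H-5β) and reversible protonation leaves the C-6 ester on the convex β face trans to C-4.

Step 13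
Reactants: 18 γ-lactone diester
Product: 19 γ-lactone with H and methyl on C-4 (both epimers)
Conditions: LiCl, H2O (2 equiv), DMSO, 150 °C
Reagents that add atoms: none
Why: Krapcho demethoxycarbonylation removes the malonate-type methyl ester (chloride attack at its methyl group, then loss of carbon dioxide) and should leave the lactone and the isolated C-7 ester, the configuration of C-4 being immaterial at this stage.

Step 14
Reactants: 19 γ-lactone with H and methyl on C-4; 20 prop-2-enal (acrolein)
Product: 21 4-(1-hydroxyprop-2-en-1-yl) lactone (quaternary C-4 with the C-3 arm exo and the methyl endo; both C-3 epimers)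
Conditions: LiN(i-Pr)2 (2.2 equiv), THF, −78 °C; acrolein, −78 °C; AcOH
Reagents that add atoms: none
Why: Aldol addition of the lactone lithium enolate (the lactone α-hydrogen is more acidic and less hindered than H-6) to acrolein, which approaches the exo face of the cis-fused lactone/ring B bicycle syn to H-5 and H-10, so that C-3 ends exo and the methyl endo at the new quaternary C-4.

Step 15
Reactants: 21 4-(1-hydroxyprop-2-en-1-yl) lactone
Product: 22 4-acryloyl lactone (vinyl ketone)
Conditions: Dess–Martin periodinane, CH2Cl2, 0 °C to rt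
Reagents that add atoms: none
Why: Dess–Martin oxidation should convert both C-3 epimers of the allylic alcohol into one non-enolizable vinyl ketone without touching the tertiary alcohol.

Step 16
Reactants: 22 4-acryloyl lactone
Product: 24 4-(2-bromoacryloyl) lactone, via dibromide 23 (not isolated)
Conditions: Br2 (1.0 equiv), CH2Cl2, −78 °C; then Et3N, 0 °C
Reagents that add atoms: bromine, BrBr
Why: Bromine addition to the vinyl ketone and amine-induced loss of HBr through the acidic α-hydrogen give the 2-bromo enone, the standard α-halogenation of an enone.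

Step 17
Reactants: 24 4-(2-bromoacryloyl) lactone
Product: 25 3-oxo 19,10-lactone 7-methyl ester (rings A to D closed; the 3-ketone of the target methyl ester)
Conditions: Bu3SnH (1.3 equiv, added over 10 h), AIBN (0.2 equiv), benzene (0.002 M), 80 °C
Reagents that add atoms: none
Why: Proposed new method: the tributyltin radical abstracts bromine to give the σ-vinyl radical at C-2, which takes H-10 by 1,5-hydrogen transfer through a six-membered transition state (H-10 is the only hydrogen five atoms away on the same exo face, and its tertiary α-acyloxy C–H bond is much weaker than the vinylic C–H bond that forms); the nucleophilic α-acyloxy radical at C-10 then adds to C-1, the β-carbon of the vinyl ketone just unmasked, and the α-keto radical at C-2 is reduced by the stannane. The closest known reaction type is radical translocation, in which a vinyl radical from a vinyl bromide undergoes 1,5-hydrogen transfer and the translocated radical cyclizes onto the alkene left behind, joined here to a Giese-type addition to an enone. Ring A closes in the 6-endo-trig mode (radical carbon C-10, chain C-5, C-4, C-3, alkene C-2=C-1), preferred over 5-exo attack at C-2 because C-1 is the polarity-matched β-carbon, C-3 is a trigonal centre within the chain, and the 5-exo product would be a strained 2-oxabicyclo[2.2.1]heptanone with a primary radical. The only new stereocentre, quaternary C-10, is controlled by the lactone: the C-10 radical stays within the cis-fused lactone/ring B bicycle and can be reached by the arm on C-4 only on the exo face from which H-10 left, so C-1 replaces H-10 with retention and the lactone bridge ends on the α face. The step needs site selectivity in the hydrogen transfer, secured by the 1,5-geometry and the cis-1,3 placement of H-10 and the acyl arm, and hydrogen transfer faster than direct reduction of the vinyl radical, secured by high dilution and slow addition of the stannane.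

Step 18
Reactants: 25 3-oxo 19,10-lactone 7-methyl ester
Product: 26 methyl ester of the target gibberellin (3β-hydroxy 19,10-lactone 7-methyl ester)
Conditions: K[HB(sec-Bu)3] (2.5 equiv), KH2PO4, THF, −78 °C
Reagents that add atoms: none
Why: The bulky borohydride should attack the C-3 ketone along the equatorial trajectory and give the axial 3β-alcohol, the phosphate buffer suppressing retro-aldol epimerization of the β-hydroxy lactone.

Step 19
Reactants: 26 methyl ester of the target gibberellin
Product: 27 target gibberellin (3β-hydroxy, 16-exo-hydroxy-16-methyl, 19,10-lactone, free 7-carboxylic acid)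
Conditions: LiSCH2CH2CH3 (lithium propane-1-thiolate, 5 equiv), HMPA, rt; then 1 M HCl
Reagents that add atoms: none
Why: Nucleophilic demethylation of the hindered C-7 methyl ester by thiolate attack at the methyl carbon frees the acid without hydroxide, so the lactone and the base-sensitive 3β-hydroxyl should be preserved.

**Compound list**

1 | cyclopentane-1,3-dione | O=C1CCC(=O)C1 | starting material
2 | 2,3-dibromoprop-1-ene | C=C(Br)CBr | starting material
3 | 2-(2-bromoprop-2-en-1-yl)cyclopentane-1,3-dione | C=C(Br)CC1C(=O)CCC1=O | intermediate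
4 | 2-(2-bromoprop-2-en-1-yl)-3-(2-methylpropoxy)cyclopent-2-en-1-one | C=C(Br)CC1=C(OCC(C)C)CCC1=O | intermediate
5 | 2-(2-bromoprop-2-en-1-yl)-3-(2-methylpropoxy)cyclopent-2-en-1-ol | C=C(Br)CC1=C(OCC(C)C)CCC1O | intermediate (not isolated)
6 | 2-(2-bromoprop-2-en-1-yl)cyclopent-2-en-1-one | C=C(Br)CC1=CCCC1=O | intermediate
7 | buta-1,3-diene | C=CC=C | starting material
8 | cis-7a-(2-bromoprop-2-en-1-yl)-2,3,3a,4,7,7a-hexahydro-1H-inden-1-one (C-8, C-9 as in the target) | C1[C@@H]2CC=CC[C@]2(CC(Br)=C)C(=O)C1 | intermediate
9 | tricyclic 6-ketone with 16-methylene (rings B, C, D) | C1[C@@H]2CC[C@@H]3C[C@]2(CC3=C)C(=O)C1 | intermediate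
10 | C-6 enol triflate of 9 (C-5=C-6) | C1[C@@H]2CC[C@@H]3C[C@]2(CC3=C)C(OS(=O)(=O)C(F)(F)F)=C1 | intermediate
11 | methyl 5-ene-7-oate with 16-methylene | C1[C@@H]2CC[C@@H]3C[C@]2(CC3=C)C(C(=O)OC)=C1 | intermediate
12 | 17-(acetoxymercurio)-16-hydroxy 5-ene-7-oate | C1[C@@H]2CC[C@@H]3C[C@]2(C[C@@]3(C[Hg]OC(C)=O)O)C(C(=O)OC)=C1 | intermediate (not isolated)
13 | methyl 16-hydroxy-16-methyl 5-ene-7-oate (16-OH exo) | C1[C@@H]2CC[C@@H]3C[C@]2(C[C@@]3(C)O)C(C(=O)OC)=C1 | intermediate
14 | methyl 16-hydroxy-10-oxo-5-ene-7-oate | O=C1[C@@H]2CC[C@@H]3C[C@]2(C[C@@]3(C)O)C(C(=O)OC)=C1 | intermediate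
15 | methyl 10α,16-dihydroxy-5-ene-7-oate | O[C@@H]1[C@@H]2CC[C@@H]3C[C@]2(C[C@@]3(C)O)C(C(=O)OC)=C1 | intermediate
16 | 3-methoxy-2-methyl-3-oxopropanoic acid | COC(=O)C(C)C(=O)O | starting material
17 | 10α-O-(3-methoxy-2-methyl-3-oxopropanoyl) ester of 15 | COC(=O)C(C)C(=O)O[C@@H]1[C@@H]2CC[C@@H]3C[C@]2(C[C@@]3(C)O)C(C(=O)OC)=C1 | intermediate
18 | 19,10-γ-lactone with methyl and CO2Me on C-4 (both C-4 epimers), H-5β, 6β-CO2Me | COC(=O)C1(C)C(=O)O[C@@H]2[C@@H]3CC[C@@H]4C[C@]3(C[C@@]4(C)O)[C@@H](C(=O)OC)[C@@H]21 | intermediate
19 | 19,10-γ-lactone with H and methyl on C-4 (both C-4 epimers) | CC1C(=O)O[C@@H]2[C@@H]3CC[C@@H]4C[C@]3(C[C@@]4(C)O)[C@@H](C(=O)OC)[C@@H]21 | intermediate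
20 | prop-2-enal (acrolein) | C=CC=O | starting material
21 | 4-(1-hydroxyprop-2-en-1-yl) lactone (C-3 arm exo, methyl endo; both C-3 epimers) | C[C@]1(C(O)C=C)C(=O)O[C@@H]2[C@@H]3CC[C@@H]4C[C@]3(C[C@@]4(C)O)[C@@H](C(=O)OC)[C@@H]21 | intermediate
22 | 4-acryloyl lactone | C[C@]1(C(=O)C=C)C(=O)O[C@@H]2[C@@H]3CC[C@@H]4C[C@]3(C[C@@]4(C)O)[C@@H](C(=O)OC)[C@@H]21 | intermediate
23 | 4-(2,3-dibromopropanoyl) lactone | C[C@]1(C(=O)C(Br)CBr)C(=O)O[C@@H]2[C@@H]3CC[C@@H]4C[C@]3(C[C@@]4(C)O)[C@@H](C(=O)OC)[C@@H]21 | intermediate (not isolated)
24 | 4-(2-bromoacryloyl) lactone | C[C@]1(C(=O)C(Br)=C)C(=O)O[C@@H]2[C@@H]3CC[C@@H]4C[C@]3(C[C@@]4(C)O)[C@@H](C(=O)OC)[C@@H]21 | intermediate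
25 | 3-oxo 19,10-lactone 7-methyl ester (3-ketone of the target methyl ester) | C[C@@]12C(=O)O[C@]3(CCC1=O)[C@@H]1CC[C@@H]4C[C@]1(C[C@@]4(C)O)[C@@H](C(=O)OC)[C@@H]32 | intermediate
26 | methyl ester of the target gibberellin (3β-hydroxy 19,10-lactone 7-methyl ester) | C[C@@]12C(=O)O[C@]3(CC[C@@H]1O)[C@@H]1CC[C@@H]4C[C@]1(C[C@@]4(C)O)[C@@H](C(=O)OC)[C@@H]32 | intermediate
27 | target gibberellin (3β-hydroxy, 16-exo-hydroxy-16-methyl, 19,10-lactone, 7-carboxylic acid) | C[C@@]12C(=O)O[C@]3(CC[C@@H]1O)[C@@H]1CC[C@@H]4C[C@]1(C[C@@]4(C)O)[C@@H](C(=O)O)[C@@H]32 | target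

**Step count and risks**

Total step count: 19. Longest linear sequence: 19 steps (from 1).

Steps most likely to fail:

Step 17. The vinyl radical may be reduced by the stannane before it has taken H-10, the tin radical may add to C-1 of the bromo enone instead of abstracting bromine, or the C-10 radical may close in the 5-exo mode. The fallback uses known chemistry, a reductive ketyl–enone cyclization on the ring-opened keto ester; it sets out from 21 and returns at 25. The carbinol of 21 is silylated (TBSCl, imidazole, DMF) to the silyl ether F1. The lactone is opened with LiOH (THF/H2O) and the 10-hydroxy carboxylate is oxidized in the same pot (2-azaadamantane N-oxyl, NaOCl, pH 9) to the 10-oxo acid F2. Me3SiCHN2 gives the keto diester F3, HF·pyridine frees the allylic alcohol F4, and Dess–Martin oxidation gives the vinyl ketone F5. SmI2 (2.2 equiv, THF/MeOH, −78 °C) should then join C-10 to C-1 by reductive ketyl–enone coupling in the 6-endo mode. Chelation of trivalent samarium between the ketyl oxygen and the C-19 ester carbonyl should hold O-10 on the α face, so that C-1 arrives on the β face. The samarium alkoxide then closes the lactone onto the C-19 methyl ester to give 25.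

Step 4. The α-substituted enone may react sluggishly with butadiene, or the catalyst may discriminate its faces poorly. The fallback replaces asymmetric catalysis by a reagent-controlled separation; it sets out from 6 and returns at 8. An EtAlCl2-promoted Diels–Alder reaction gives the racemic cis-adduct F6. Reduction with H3B·SMe2 and (S)-1-methyl-3,3-diphenyltetrahydro-1H,3H-pyrrolo[1,2-c][1,3,2]oxazaborole (10 mol%) should convert the two enantiomers into two diastereomeric carbinols with the same new configuration at C-6, separable on silica. The diastereomer with the ring fusion of 8, the carbinol F7, is oxidized with Dess–Martin periodinane to 8.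

Step 9. Hydrogen abstraction at the allylic position of the electron-poor alkene may be slow, the product may be over-oxidized, or C-9 may epimerize next to the new ketone. The fallback replaces oxidation, reduction and acylation by allylic bromination and substitution with inversion; it sets out from 13 and returns at 17. N-Bromosuccinimide with AIBN in PhCF3 at 80 °C should brominate C-10 from the convex β face to give the allylic bromide F8. The caesium salt of 16 (Cs2CO3, DMF, rt) then displaces bromide with inversion to give 17.

**Further compounds**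

F1 | step 17 | tert-butyldimethylsilyl ether of 21 at O-3 | C[C@]1(C(O[Si](C)(C)C(C)(C)C)C=C)C(=O)O[C@@H]2[C@@H]3CC[C@@H]4C[C@]3(C[C@@]4(C)O)[C@@H](C(=O)OC)[C@@H]21
F2 | step 17 | ring-opened 10-oxo 19-acid (3-silyloxy, 7-methyl ester) | C[C@](C(O[Si](C)(C)C(C)(C)C)C=C)(C(=O)O)[C@@H]1C(=O)[C@@H]2CC[C@@H]3C[C@]2(C[C@@]3(C)O)[C@H]1C(=O)OC
F3 | step 17 | 10-oxo 7,19-dimethyl ester (3-silyloxy) | C[C@](C(O[Si](C)(C)C(C)(C)C)C=C)(C(=O)OC)[C@@H]1C(=O)[C@@H]2CC[C@@H]3C[C@]2(C[C@@]3(C)O)[C@H]1C(=O)OC
F4 | step 17 | 3-hydroxy-10-oxo 7,19-dimethyl ester | C[C@](C(O)C=C)(C(=O)OC)[C@@H]1C(=O)[C@@H]2CC[C@@H]3C[C@]2(C[C@@]3(C)O)[C@H]1C(=O)OC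
F5 | step 17 | 3,10-dioxo 7,19-dimethyl ester (vinyl ketone) | C[C@](C(=O)C=C)(C(=O)OC)[C@@H]1C(=O)[C@@H]2CC[C@@H]3C[C@]2(C[C@@]3(C)O)[C@H]1C(=O)OC
F6 | step 4 | racemic cis-7a-(2-bromoprop-2-en-1-yl)-2,3,3a,4,7,7a-hexahydro-1H-inden-1-one | C1[C@@H]2CC=CC[C@]2(CC(Br)=C)C(=O)C1.C1[C@H]2CC=CC[C@@]2(CC(Br)=C)C(=O)C1
F7 | step 4 | (1R)-carbinol of 8 (C-6 alcohol, ring fusion as in 8) | C1[C@@H]2CC=CC[C@]2(CC(Br)=C)[C@H](O)C1
F8 | step 9 | methyl 10β-bromo-16-hydroxy-5-ene-7-oate | Br[C@H]1[C@@H]2CC[C@@H]3C[C@]2(C[C@@]3(C)O)C(C(=O)OC)=C1
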